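The ash run stopped short.

| setting | birch | ash | grey | ochre | red |
|---|---|---|---|---|---|
| starting complex | 2 mM | 2 mM | 2.0 mM | 2.0 mM | 2.0 mM |
| incoming ligand | 1.9 mM | 4.8 mM | 2.40 mM | 5.00 mM | 6.00 mM |
| remark | run made earlier | run made earlier |  |  |  |
| time |  |  | 10 min | 10 min | 10 min |

| run | time / min | complex with two exchanged / % | complex with one exchanged / % |
|---|---|---|---|
| birch | 2.00 | 22.7 | 21.0 |
| birch | 4.00 | 30.0 | 19.8 |
| birch | 6.00 | 32.8 | 18.6 |
| birch | 8.00 | 32.0 | 18.6 |
| birch | 10.0 | 32.5 | 19.8 |
| ash | 0.833 | 37.5 | 19.6 |
| ash | 2.50 | 67.7 | 13.3 |
| ash | 5.00 | 75.1 | 13.5 |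
| ash | 8.00 | 78.2 | 14.1 |
| ash | 10.0 | 76.7 | 13.7 |

(standard deviation of a reading: 1 percentage point)



- final complex with two exchanged, as a percentage of the starting complex charged, for each flask in turn (grey, ochre, red)

Ash was charged 4.8 mM of incoming ligand, and 4.00 mM would have exchanged both places on every starting complex. Yet the complex with two exchanged read 75.1 % at 5.00 min and 76.7 % at 10.0 min, which is flat within the scatter. I assumed that each exchange takes up one incoming ligand and sets free one leaving ligand. Ash at 10.0 min then held 3.34 mM of leaving ligand and 1.46 mM of incoming ligand outside the complexes, so the ligand had not run out.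

Counting half-lives showed how far ash had gone. In ash the gap to the final reading closed with a half-life of 0.785 min, so 10.0 min held 12.7 half-lives, which says that ash had levelled off but not why it had stopped.

From ash I kept 12.8 as the stopping quotient, [complex with two exchanged]·[leaving ligand] over [complex with one exchanged]·[incoming ligand]. Birch, with its different charge, read 13.6, close to the ash figure. On that agreement between two charges I read both plateaus as equilibrium, which is thermodynamic control. For ochre I held the complex with one exchanged at ash's 13.7 % and solved the quotient against the ligand balance, which gave 79.3 % of the complex with two exchanged.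

The forecast gave 42 %, 78.6 % and 85.4 % for grey, ochre and red, on the ground that “Both runs plateau by about 6 min, so 10 min should reach equilibrium.”

The flasks gave 41.9 % in grey, 78.7 % in ochre and 85.5 % in red.

    complex with one exchanged + incoming ligand ⇌ leaving ligand + complex with two exchanged (K = 28.0, k = 25.0 /M/s)
    incoming ligand ⇌ dormant form (K = 1.10, k = 0.160 /s)
    incoming ligand → decomposition product (k = 7.30 × 10⁻⁶ /s)
    starting complex + incoming ligand ⇌ leaving ligand + complex with one exchanged (K = 6.60, k = 9.60 /M/s)

Ochre at 10.0 min held 0.836 mM of the dormant form beside 0.760 mM of incoming ligand, and together these make up the ligand my balance had counted as left. Counted that way, the stopping quotient in ochre came to 13.3. The red flask, with 9.75 % of the complex with one exchanged and 1.25 mM of the dormant form, came to 13.3.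

(All runs were computed for substances that don't exist; scatter was added.)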